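C1 ketone, C4/C5 epoxide, C6 lactone carbinol, C7=C11 butenolide olefin, C8 acyloxy carbon, C9 methylene, C10 methyl-bearing methine, C12 lactone carbonyl, C13 acetoxymethyl and C14/C15 methyls are the germacranolide locants used throughout.
Retrosynthetic cuts, in order: the C12–O6 lactone bond and the O8 ester; C9–C10 (ring closure); C10–C14; C1–C10; C11–C13; C7–C8 together with C11–I; C6–C7; this leaves nerol (C1–C6 and C15).
Enabling feature: the C1 ketone and the C8 oxygen sit 1,4 across C9–C10, so with C8 raised to a ketone conjugated to C7=C11, C9 becomes an α-keto bromide, and with a temporary allyl carboxylate on C10 next to C1, C10 becomes a soft carbon nucleophile.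
Forward order: the open chain is built linearly from nerol, the ten-membered carbocycle is closed by C9–C10 alkylation, and the butenolide ring is closed last by lactonisation of O6 onto C12.
Stereochemistry: C4/C5 from Sharpless epoxidation of the Z-olefin (cis-epoxide); C6 from catalyst-controlled alkynylation; C7=C11 geometry from syn-carbocupration; C8 from CBS reduction; C10 from enantioselective decarboxylative protonation.

Key step: step 11

Assumption: the enantiomer of each chiral catalyst named in steps 3, 13 and 17 is the one its usual facial model predicts for this substrate; the antipodal catalyst is taken if a model compound shows the opposite sense.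

Step 1
Reactants: 1 nerol
Product: 2 (2S,3R)-2,3-epoxynerol
Conditions: Ti(OiPr)4 (10 mol%), L-(+)-diethyl tartrate (12 mol%), t-BuOOH, 4 Å MS, CH2Cl2, −20 °C
Reagents that add atoms: tert-butyl hydroperoxide CC(C)(C)OO
Why: Katsuki–Sharpless asymmetric epoxidation touches only the allylic olefin, L-(+)-tartrate should give the (2S,3R)-epoxide, and syn oxygen transfer to the Z-olefin fixes the cis arrangement of the ring carbons on the future C4/C5 epoxide.

Step 2
Reactants: 2 (2S,3R)-2,3-epoxynerol
Product: 3 (2R,3R)-3-methyl-3-(4-methylpent-3-en-1-yl)oxirane-2-carbaldehyde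
Conditions: TEMPO (10 mol%), PhI(OAc)2, CH2Cl2, rt
Reagents that add atoms: none
Why: TEMPO/PhI(OAc)2 oxidation of a primary alcohol to the aldehyde is neutral and should spare the epoxide and its α-centre.

Step 3
Reactants: 3 (2R,3R)-3-methyl-3-(4-methylpent-3-en-1-yl)oxirane-2-carbaldehyde; 4 methyl propiolate
Product: 5 methyl (4S)-4-hydroxy-4-[(2S,3R)-3-methyl-3-(4-methylpent-3-en-1-yl)oxiran-2-yl]but-2-ynoate
Conditions: Me2Zn (3 equiv), (S,S)-ProPhenol (20 mol%), Ph3PO (40 mol%), toluene, 4 °C; then aq. NH4Cl
Reagents that add atoms: none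
Why: Zinc–ProPhenol catalysed asymmetric alkynylation with the zinc acetylide of methyl propiolate should set the (S)-carbinol at C6 under catalyst control, which is expected to override the modest intrinsic bias of the epoxy aldehyde.

Step 4
Reactants: 5 methyl (4S)-4-hydroxy-4-[(2S,3R)-3-methyl-3-(4-methylpent-3-en-1-yl)oxiran-2-yl]but-2-ynoate
Product: 6 methyl (4S)-4-(tert-butyldimethylsilyloxy)-4-[(2S,3R)-3-methyl-3-(4-methylpent-3-en-1-yl)oxiran-2-yl]but-2-ynoate
Conditions: TBSCl, imidazole, DMF, rt
Reagents that add atoms: tert-butyldimethylsilyl chloride CC(C)(C)[Si](C)(C)Cl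
Why: Routine silylation of a secondary propargylic alcohol, which keeps O6 from lactonising until the last step.

Step 5
Reactants: 6 methyl (4S)-4-(tert-butyldimethylsilyloxy)-4-[(2S,3R)-3-methyl-3-(4-methylpent-3-en-1-yl)oxiran-2-yl]but-2-ynoate; 7 ethyl vinyl ether
Product: 9 methyl (2Z,4S)-4-(tert-butyldimethylsilyloxy)-3-(1-ethoxyethenyl)-2-iodo-4-[(2S,3R)-3-methyl-3-(4-methylpent-3-en-1-yl)oxiran-2-yl]but-2-enoate, via alkenylcopper adduct 8 (not isolated)
Conditions: 7, t-BuLi, THF, −78 to 0 °C; CuI (0.5 equiv), −40 °C; then 6, −78 °C; then I2 (THF), −78 °C; aq. Na2S2O3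
Reagents that add atoms: iodine II
Why: Syn-carbocupration of the ynoate by a Gilman-type α-alkoxyvinyl cuprate puts C8 on C7 and copper on C11 cis to each other, and iodinolysis of the alkenylcopper at −78 °C with retention fixes the tetrasubstituted C7=C11 geometry (C6 cis to the ester).

Step 6
Reactants: 9 methyl (2Z,4S)-4-(tert-butyldimethylsilyloxy)-3-(1-ethoxyethenyl)-2-iodo-4-[(2S,3R)-3-methyl-3-(4-methylpent-3-en-1-yl)oxiran-2-yl]but-2-enoate; 10 (tributylstannyl)methanol
Product: 12 methyl (2E,4S)-2-(acetoxymethyl)-4-(tert-butyldimethylsilyloxy)-3-(1-ethoxyethenyl)-4-[(2S,3R)-3-methyl-3-(4-methylpent-3-en-1-yl)oxiran-2-yl]but-2-enoate, via allylic alcohol 11 (not isolated)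
Conditions: Pd2(dba)3 (5 mol%), AsPh3, CuI (cat.), NMP, 50 °C; crude product then Ac2O, pyridine, DMAP (cat.), CH2Cl2, 0 °C
Reagents that add atoms: acetic anhydride CC(=O)OC(C)=O
Why: Stille coupling of the alkenyl iodide with the hydroxymethyl stannane installs C13 with retention of olefin geometry, and the crude allylic alcohol is acetylated at once so that it cannot add to the neighbouring enol ether.

Step 7
Reactants: 12 methyl (2E,4S)-2-(acetoxymethyl)-4-(tert-butyldimethylsilyloxy)-3-(1-ethoxyethenyl)-4-[(2S,3R)-3-methyl-3-(4-methylpent-3-en-1-yl)oxiran-2-yl]but-2-enoate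
Product: 13 methyl (2E,4S)-2-(acetoxymethyl)-3-(bromoacetyl)-4-(tert-butyldimethylsilyloxy)-4-[(2S,3R)-3-methyl-3-(4-methylpent-3-en-1-yl)oxiran-2-yl]but-2-enoate
Conditions: NBS (1.05 equiv), THF–H2O (4:1), −20 to 0 °C
Reagents that add atoms: N-bromosuccinimide O=C1CCC(=O)N1Br; water O
Why: Electrophilic bromination of the enol ether in water (bromo-hydration, then loss of ethanol) gives the bromomethyl ketone, the enol ether being far more nucleophilic than the trisubstituted olefin or the electron-poor tetrasubstituted one.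

Step 8
Reactants: 13 methyl (2E,4S)-2-(acetoxymethyl)-3-(bromoacetyl)-4-(tert-butyldimethylsilyloxy)-4-[(2S,3R)-3-methyl-3-(4-methylpent-3-en-1-yl)oxiran-2-yl]but-2-enoate
Product: 14 methyl (2E,4S)-2-(acetoxymethyl)-3-(bromoacetyl)-4-(tert-butyldimethylsilyloxy)-4-[(2S,3R)-3-methyl-3-(3-oxopropyl)oxiran-2-yl]but-2-enoate
Conditions: O3, acetone–H2O (95:5), 0 °C, stopped at the first excess of ozone (Sudan Red 7B as indicator); N2 purge
Reagents that add atoms: ozone [O-][O+]=O
Why: Ozonolysis cleaves only the electron-rich trisubstituted olefin, and in wet acetone water intercepts the acetone carbonyl oxide as a hydroxy hydroperoxide that collapses to acetone and H2O2, so the C1 aldehyde forms directly and neither a nucleophilic reductant nor an amine meets the bromomethyl ketone, while the doubly acceptor-substituted C7=C11 olefin is inert.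

Step 9
Reactants: 15 glycine allyl ester p-toluenesulfonate
Product: 16 allyl diazoacetate
Conditions: NaNO2, H2SO4 (cat.), CH2Cl2–H2O, −5 °C
Reagents that add atoms: sodium nitrite [Na+].[O-]N=O
Why: Diazotisation of a glycine ester is the standard preparation of alkyl diazoacetates.

Step 10
Reactants: 14 methyl (2E,4S)-2-(acetoxymethyl)-3-(bromoacetyl)-4-(tert-butyldimethylsilyloxy)-4-[(2S,3R)-3-methyl-3-(3-oxopropyl)oxiran-2-yl]but-2-enoate; 16 allyl diazoacetate
Product: 17 methyl (2E,4S)-2-(acetoxymethyl)-4-{(2S,3R)-3-[5-(allyloxy)-3,5-dioxopentyl]-3-methyloxiran-2-yl}-3-(bromoacetyl)-4-(tert-butyldimethylsilyloxy)but-2-enoate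
Conditions: SnCl2 (20 mol%), CH2Cl2, 0 °C to rt
Reagents that add atoms: none
Why: Roskamp homologation, in which SnCl2-promoted addition of the diazoacetate to the aldehyde is followed by 1,2-hydride shift with loss of N2, gives the β-keto ester (C1 ketone, C10 methylene), and ketones do not react under these conditions.

Step 11
Reactants: 17 methyl (2E,4S)-2-(acetoxymethyl)-4-{(2S,3R)-3-[5-(allyloxy)-3,5-dioxopentyl]-3-methyloxiran-2-yl}-3-(bromoacetyl)-4-(tert-butyldimethylsilyloxy)but-2-enoate
Product: 18 cyclised β-keto ester (ten-membered 1,8-diketone, allyl ester on C10, (4R,5S)-cis-epoxide, (6S)-silyl ether, C7=C11 olefin carrying CO2Me cis to C6 and CH2OAc cis to C8)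
Conditions: Cs2CO3 (3 equiv), Bu4NI (10 mol%), MeCN, rt, slow syringe-pump addition of 17 (final 0.002 M)
Reagents that add atoms: none
Why: Cs2CO3 deprotonates the β-keto ester methylene C10 (between the C1 ketone and the allyl ester), and the caesium enolate displaces bromide (iodide after exchange in the flask) from C9 in an SN2 reaction that the adjacent C8 carbonyl accelerates strongly over an unactivated primary halide. The closest known reaction types are the β-keto ester/α-halo ketone synthesis of 1,4-diketones and the high-dilution caesium carbonate ring closure of malonates and β-keto esters onto activated halides. The ten-membered carbocycle closes in the 10-exo-tet mode, helped by the cis-epoxide at C4–C5 and the tetrasubstituted C7=C11 olefin, which act as turn elements. The only new stereocentre, C10, is left uncontrolled on purpose, because it is epimerisable here, becomes quaternary in step 12 and is set finally in step 17. The step needs carbon rather than oxygen alkylation (soft caesium enolate, soft iodide, MeCN), ring closure rather than oligomerisation (slow addition to high dilution) and attack at C9 rather than at the epoxide or the allylic acetate (both far poorer electrophiles for a stabilised enolate). The carbonate base is too weak to remove the C6 proton, so the C6 configuration and the olefin geometry should survive.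

Step 12
Reactants: 18 cyclised β-keto ester
Product: 19 C10-methylated β-keto ester (C10 quaternary with methyl and allyl ester, both C10 epimers)
Conditions: MeI, K2CO3, acetone, rt
Reagents that add atoms: iodomethane CI
Why: C-methylation of the cyclic β-keto ester, the only carbon acid that carbonate deprotonates, installs C14 and makes C10 quaternary, which shields the C1 ketone in step 13, while the configuration formed here is erased in step 17.

Step 13
Reactants: 19 C10-methylated β-keto ester
Product: 20 (8S)-allylic alcohol (C1 ketone and C10 allyl ester retained)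
Conditions: (R)-2-methyl-CBS-oxazaborolidine, catecholborane, toluene, −78 °C
Reagents that add atoms: none
Why: Corey–Bakshi–Shibata reduction of the conjugated C8 ketone (alkenyl C7 as the large group, ring CH2 C9 as the small one) with the (R)-catalyst should give the (8S)-alcohol, while the C1 ketone next to quaternary C10 is reduced far more slowly by catecholborane at −78 °C.

Step 14
Reactants: 21 methyl 2-(hydroxymethyl)acrylate
Product: 22 methyl 2-[(tert-butyldimethylsilyloxy)methyl]acrylate
Conditions: TBSCl, imidazole, CH2Cl2, 0 °C to rt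
Reagents that add atoms: tert-butyldimethylsilyl chloride CC(C)(C)[Si](C)(C)Cl
Why: Routine silylation of a primary allylic alcohol.

Step 15
Reactants: 22 methyl 2-[(tert-butyldimethylsilyloxy)methyl]acrylate
Product: 23 2-[(tert-butyldimethylsilyloxy)methyl]acrylic acid
Conditions: LiOH, THF–H2O, 0 °C; then 1 M HCl to pH 4
Reagents that add atoms: lithium hydroxide [Li+].[OH-]
Why: Mild saponification of the methyl ester, in which the primary silyl ether should survive cold aqueous LiOH.

Step 16
Reactants: 20 (8S)-allylic alcohol; 23 2-[(tert-butyldimethylsilyloxy)methyl]acrylic acid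
Product: 24 C8 acrylate ester (ester of 20 with acid 23)
Conditions: DCC, DMAP (cat.), CH2Cl2, 0 °C to rt
Reagents that add atoms: none
Why: Steglich esterification of the secondary allylic alcohol with retention at C8, run directly on freshly prepared 20 so that the free hydroxyl has no time to close a hemiketal on C1 or a lactone on the C10 ester.

Step 17
Reactants: 24 C8 acrylate ester
Product: 25 (10R)-methyl ketone (bis-silyl seco ester of the target, allyl carboxylate removed)
Conditions: Pd2(dba)3 (5 mol%), (S)-t-BuPHOX (12.5 mol%), Meldrum's acid (2.5 equiv), 1,4-dioxane, rt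
Reagents that add atoms: none
Why: Palladium-catalysed decarboxylative protonation of an α-quaternary allyl β-keto ester, in which zerovalent palladium ionises the allyl ester, CO2 is lost and Meldrum's acid protonates the C1/C10 enolate inside the chiral PHOX–palladium environment, should set the 10R methine under catalyst control, while the hindered tetrasubstituted allylic acetate and C8 ester should not ionise.

Step 18
Reactants: 25 (10R)-methyl ketone
Product: 27 CNP0258719.1, via hydroxy ester 26 (not isolated)
Conditions: HF·pyridine, excess pyridine, THF, 0 °C to rt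
Reagents that add atoms: none
Why: Pyridine-buffered HF·pyridine should remove both silyl ethers without opening the trisubstituted epoxide, and the freed C6 hydroxyl, held cis to the methyl ester across C7=C11, lactonises to the butenolide with loss of methanol.

Compound list
1 | nerol | CC(C)=CCC/C(C)=C\CO | starting material
2 | (2S,3R)-2,3-epoxynerol | CC(C)=CCC[C@@]1(C)O[C@H]1CO | intermediate
3 | (2R,3R)-3-methyl-3-(4-methylpent-3-en-1-yl)oxirane-2-carbaldehyde | CC(C)=CCC[C@@]1(C)O[C@H]1C=O | intermediate
4 | methyl propiolate | C#CC(=O)OC | starting material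
5 | methyl (4S)-4-hydroxy-4-[(2S,3R)-3-methyl-3-(4-methylpent-3-en-1-yl)oxiran-2-yl]but-2-ynoate | CC(C)=CCC[C@@]1(C)O[C@H]1[C@@H](O)C#CC(=O)OC | intermediate
6 | methyl (4S)-4-(tert-butyldimethylsilyloxy)-4-[(2S,3R)-3-methyl-3-(4-methylpent-3-en-1-yl)oxiran-2-yl]but-2-ynoate | CC(C)=CCC[C@@]1(C)O[C@H]1[C@@H](O[Si](C)(C)C(C)(C)C)C#CC(=O)OC | intermediate
7 | ethyl vinyl ether | C=COCC | starting material
8 | alkenylcopper adduct (copper on C11, cis to the 1-ethoxyvinyl group; drawn without its cuprate counter-ligand) | CC(C)=CCC[C@@]1(C)O[C@H]1[C@@H](O[Si](C)(C)C(C)(C)C)/C(C(=C)OCC)=C(/[Cu])C(=O)OC | intermediate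
9 | methyl (2Z,4S)-4-(tert-butyldimethylsilyloxy)-3-(1-ethoxyethenyl)-2-iodo-4-[(2S,3R)-3-methyl-3-(4-methylpent-3-en-1-yl)oxiran-2-yl]but-2-enoate | CC(C)=CCC[C@@]1(C)O[C@H]1[C@@H](O[Si](C)(C)C(C)(C)C)/C(C(=C)OCC)=C(/I)C(=O)OC | intermediate
10 | (tributylstannyl)methanol | CCCC[Sn](CCCC)(CCCC)CO | starting material
11 | allylic alcohol: methyl (2E,4S)-4-(tert-butyldimethylsilyloxy)-3-(1-ethoxyethenyl)-2-(hydroxymethyl)-4-[(2S,3R)-3-methyl-3-(4-methylpent-3-en-1-yl)oxiran-2-yl]but-2-enoate | CC(C)=CCC[C@@]1(C)O[C@H]1[C@@H](O[Si](C)(C)C(C)(C)C)/C(C(=C)OCC)=C(/CO)C(=O)OC | intermediate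
12 | methyl (2E,4S)-2-(acetoxymethyl)-4-(tert-butyldimethylsilyloxy)-3-(1-ethoxyethenyl)-4-[(2S,3R)-3-methyl-3-(4-methylpent-3-en-1-yl)oxiran-2-yl]but-2-enoate | CC(C)=CCC[C@@]1(C)O[C@H]1[C@@H](O[Si](C)(C)C(C)(C)C)/C(C(=C)OCC)=C(/COC(C)=O)C(=O)OC | intermediate
13 | methyl (2E,4S)-2-(acetoxymethyl)-3-(bromoacetyl)-4-(tert-butyldimethylsilyloxy)-4-[(2S,3R)-3-methyl-3-(4-methylpent-3-en-1-yl)oxiran-2-yl]but-2-enoate | CC(C)=CCC[C@@]1(C)O[C@H]1[C@@H](O[Si](C)(C)C(C)(C)C)/C(C(=O)CBr)=C(/COC(C)=O)C(=O)OC | intermediate
14 | methyl (2E,4S)-2-(acetoxymethyl)-3-(bromoacetyl)-4-(tert-butyldimethylsilyloxy)-4-[(2S,3R)-3-methyl-3-(3-oxopropyl)oxiran-2-yl]but-2-enoate | O=CCC[C@@]1(C)O[C@H]1[C@@H](O[Si](C)(C)C(C)(C)C)/C(C(=O)CBr)=C(/COC(C)=O)C(=O)OC | intermediate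
15 | glycine allyl ester p-toluenesulfonate | C=CCOC(=O)C[NH3+].Cc1ccc(cc1)S(=O)(=O)[O-] | starting material
16 | allyl diazoacetate | C=CCOC(=O)C=[N+]=[N-] | intermediate
17 | methyl (2E,4S)-2-(acetoxymethyl)-4-{(2S,3R)-3-[5-(allyloxy)-3,5-dioxopentyl]-3-methyloxiran-2-yl}-3-(bromoacetyl)-4-(tert-butyldimethylsilyloxy)but-2-enoate | C=CCOC(=O)CC(=O)CC[C@@]1(C)O[C@H]1[C@@H](O[Si](C)(C)C(C)(C)C)/C(C(=O)CBr)=C(/COC(C)=O)C(=O)OC | intermediate
18 | cyclised β-keto ester: ten-membered 1,8-diketone, allyl ester on C10 (both C10 epimers), (4R,5S)-cis-epoxide, (6S)-OTBS, C7=C11 olefin with CO2Me cis to C6 and CH2OAc cis to C8 | O=C1CC(C(=O)OCC=C)C(=O)CC[C@@]2(C)O[C@H]2[C@@H](O[Si](C)(C)C(C)(C)C)/C1=C(/COC(C)=O)C(=O)OC | intermediate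
19 | C10-methylated β-keto ester: as 18 with methyl and allyl ester on quaternary C10 (both C10 epimers) | O=C1CC(C)(C(=O)OCC=C)C(=O)CC[C@@]2(C)O[C@H]2[C@@H](O[Si](C)(C)C(C)(C)C)/C1=C(/COC(C)=O)C(=O)OC | intermediate
20 | (8S)-allylic alcohol: as 19 with the C8 ketone reduced to the (8S)-carbinol | O[C@H]1CC(C)(C(=O)OCC=C)C(=O)CC[C@@]2(C)O[C@H]2[C@@H](O[Si](C)(C)C(C)(C)C)/C1=C(/COC(C)=O)C(=O)OC | intermediate
21 | methyl 2-(hydroxymethyl)acrylate | C=C(CO)C(=O)OC | starting material
22 | methyl 2-[(tert-butyldimethylsilyloxy)methyl]acrylate | C=C(CO[Si](C)(C)C(C)(C)C)C(=O)OC | intermediate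
23 | 2-[(tert-butyldimethylsilyloxy)methyl]acrylic acid | C=C(CO[Si](C)(C)C(C)(C)C)C(=O)O | intermediate
24 | C8 acrylate ester: 2-[(tert-butyldimethylsilyloxy)methyl]acrylate of 20 | C=C(CO[Si](C)(C)C(C)(C)C)C(=O)O[C@H]1CC(C)(C(=O)OCC=C)C(=O)CC[C@@]2(C)O[C@H]2[C@@H](O[Si](C)(C)C(C)(C)C)/C1=C(/COC(C)=O)C(=O)OC | intermediate
25 | (10R)-methyl ketone: (4R,5S,6S,8S,10R) bis-silyl seco ester with C1 ketone, C10 methine and methyl ester on C11 | C=C(CO[Si](C)(C)C(C)(C)C)C(=O)O[C@H]1C[C@@H](C)C(=O)CC[C@@]2(C)O[C@H]2[C@@H](O[Si](C)(C)C(C)(C)C)/C1=C(/COC(C)=O)C(=O)OC | intermediate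
26 | hydroxy ester: 25 with the C6 hydroxyl and the side-chain hydroxyl free | C=C(CO)C(=O)O[C@H]1C[C@@H](C)C(=O)CC[C@@]2(C)O[C@H]2[C@@H](O)/C1=C(/COC(C)=O)C(=O)OC | intermediate
27 | CNP0258719.1 | C=C(CO)C(=O)O[C@H]1C[C@@H](C)C(=O)CC[C@@]2(C)O[C@H]2[C@H]2OC(=O)C(COC(C)=O)=C12 | target

Total step count: 18. Longest linear sequence: 15 steps (steps 1–8, 10–13 and 16–18).

The three steps most likely to fail, with one fallback each:

The ring closure of step 11 carries the highest risk. Intermolecular alkylation to oligomers, oxygen alkylation to the eleven-membered enol ether, base-induced loss of the allylic acetate through the C9 enolate, or transannular aldol reaction of the 1,4-diketone may outrun the ten-membered carbon alkylation. The fallback sets out from 17 and comes back to the route at 18, and it forms the same bond by carbonyl condensation instead of substitution. Kornblum oxidation of the bromomethyl ketone (DMSO, NaHCO3, rt) should give the α-keto aldehyde F1. An intramolecular Knoevenagel condensation of the β-keto ester methylene onto that aldehyde (piperidinium acetate, 4 Å MS, CH2Cl2, high dilution) closes C9–C10 as a double bond in the alkylidene β-keto ester F2. Conjugate reduction of this doubly activated olefin with a Hantzsch ester (CH2Cl2, rt) then gives 18.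

The C8 reduction of step 13 is the second risk. The conformation of the ten-membered ring may override the facial preference of the catalyst, or the C1 ketone may be reduced as well. The fallback sets out from 19 and comes back to the route at 24, and it corrects C8 by inversion instead of by catalyst control. Luche reduction (NaBH4, CeCl3·7H2O, MeOH, −78 °C) of the conjugated ketone should give the C8 alcohols, the C1 ketone next to quaternary C10 reacting more slowly; any 8S alcohol is 20 and follows step 16. The (8R)-alcohol F3 is esterified with acid 23 under Mitsunobu conditions (PPh3, DIAD, toluene, 0 °C) with inversion, giving 24 directly; SN2′ attack is blocked by the tetrasubstituted olefin.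

The C10 protonation of step 17 is the third risk. Protonation of the ring enolate may occur on the wrong face, or with poor facial selectivity, if the substrate bias opposes the catalyst. The fallback sets out from 24 and comes back to the route at 25, and it replaces kinetic control by thermodynamic control. Achiral decarboxylation (Pd(PPh3)4, dimedone, THF, rt) should give 25 together with the (10S)-methyl ketone F4. Because no butenolide is present yet, the mixture can be equilibrated at the α-keto methine with DBU (0.2 equiv, CH2Cl2, 0 °C), the minor epimer being recycled through the same equilibration after separation.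

Further compounds
F1 | step 11 | α-keto aldehyde (from 17, C9 aldehyde next to the C8 ketone) | C=CCOC(=O)CC(=O)CC[C@@]1(C)O[C@H]1[C@@H](O[Si](C)(C)C(C)(C)C)/C(C(=O)C=O)=C(/COC(C)=O)C(=O)OC
F2 | step 11 | alkylidene β-keto ester (ten-membered ring with a ring-cis C9=C10 double bond) | O=C1/C=C(C(=O)OCC=C)\C(=O)CC[C@@]2(C)O[C@H]2[C@@H](O[Si](C)(C)C(C)(C)C)/C1=C(/COC(C)=O)C(=O)OC
F3 | step 13 | (8R)-alcohol (C8 epimer of 20) | O[C@@H]1CC(C)(C(=O)OCC=C)C(=O)CC[C@@]2(C)O[C@H]2[C@@H](O[Si](C)(C)C(C)(C)C)/C1=C(/COC(C)=O)C(=O)OC
F4 | step 17 | (10S)-methyl ketone (C10 epimer of 25) | C=C(CO[Si](C)(C)C(C)(C)C)C(=O)O[C@H]1C[C@H](C)C(=O)CC[C@@]2(C)O[C@H]2[C@@H](O[Si](C)(C)C(C)(C)C)/C1=C(/COC(C)=O)C(=O)OC
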